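**Strategy.** The route cuts the C(sp2)–C(sp2) single bond in the middle of the (E,E,E)-triene, between the CH next to the pyranone-bearing C(CH3)= carbon and the CH=CH–C(CH3)=CH arm on the cyclohexane ring. A final Suzuki–Miyaura coupling of the (E)-iodovinyl α-methoxy-γ-pyranone with the unprotected (E,E)-dienyl pinacol boronate of the acetoxy-triol cyclohexane forms this bond with retention of both alkene geometries and delivers the target directly. The boronate comes from a Sharpless-derived vinyl lactone by anti-aldol addition, ring-closing metathesis and hydroxyl-directed dihydroxylation; the iodide comes from a triketide cyclisation.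

Key step: step 21

Remark: ring locants in the Why lines are C1 = ring carbon bearing the side chain, C2 = CH(CH3), C3 and C5 = C(CH3)(OH), C4 = CH(OAc), C6 = CH(OH); compounds 1, 8, 20 and 24 are taken as commercial.

**Step 1**
Reactants: 1 (2E)-2-methylbut-2-en-1-ol
Product: 2 [(2S,3S)-2,3-dimethyloxiran-2-yl]methanol
Conditions: Ti(OiPr)4 (cat.), L-(+)-diethyl tartrate (cat.), t-BuOOH, 4 Å MS, CH2Cl2, −20 °C
Reagents that add atoms: tert-butyl hydroperoxide, CC(C)(C)OO
Why: Sharpless asymmetric epoxidation of a primary allylic alcohol; with L-(+)-tartrate the oxygen is delivered to the face that gives the (2S,3S)-epoxide, which fixes the later C3 carbinol and, after inversion, C2.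

**Step 2**
Reactants: 2 [(2S,3S)-2,3-dimethyloxiran-2-yl]methanol
Product: 3 (2R,3S)-2,3-dimethylhex-5-ene-1,2-diol
Conditions: allylMgBr (3 equiv), CuI (10 mol %), THF/Et2O, −30 → 0 °C
Reagents that add atoms: allylmagnesium bromide, C=CC[Mg]Br
Why: Copper-catalysed Grignard opening of a 2,3-epoxy alcohol; SN2 attack at the secondary epoxide carbon (the quaternary one is blocked) goes with inversion and sets the methyl-bearing centre C2, while the tertiary C–O bond (C3) is retained.

**Step 3**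
Reactants: 3 (2R,3S)-2,3-dimethylhex-5-ene-1,2-diol
Product: 5 (4S,5R)-5-(hydroxymethyl)-4,5-dimethyloxolan-2-one, via dihydroxy acid 4 (not isolated)
Conditions: O3, CH2Cl2/MeOH, −78 °C; then 30% H2O2, aq. NaOH, 0 °C → rt; then 2 M HCl
Reagents that add atoms: ozone, [O-][O+]=O; hydrogen peroxide, OO
Why: Ozonolysis with oxidative work-up cuts the terminal alkene to the acid, and on acidification the γ-hydroxy acid should close through the tertiary hydroxyl to the five-membered lactone, as γ,δ-dihydroxy acids generally do.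

**Step 4**
Reactants: 5 (4S,5R)-5-(hydroxymethyl)-4,5-dimethyloxolan-2-one
Product: 6 (2R,3S)-2,3-dimethyl-5-oxooxolane-2-carbaldehyde
Conditions: Dess–Martin periodinane, CH2Cl2, rt
Reagents that add atoms: none
Why: Dess–Martin oxidation of the neopentyl-type primary alcohol; the aldehyde has no α-hydrogen, so the adjacent quaternary centre cannot epimerise.

**Step 5**
Reactants: 6 (2R,3S)-2,3-dimethyl-5-oxooxolane-2-carbaldehyde
Product: 7 (4S,5S)-5-ethenyl-4,5-dimethyloxolan-2-one
Conditions: Ph3PCH3Br, KHMDS, THF, −78 → 0 °C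
Reagents that add atoms: methyltriphenylphosphonium bromide, C[P+](c1ccccc1)(c1ccccc1)c1ccccc1.[Br-]
Why: Wittig methylenation; at low temperature the aldehyde should react far faster with the ylide than the lactone carbonyl.

**Step 6**
Reactants: 7 (4S,5S)-5-ethenyl-4,5-dimethyloxolan-2-one; 8 2-methylprop-2-enal (methacrolein)
Product: 10 (3R,4S,5S)-5-ethenyl-3-[(1S)-1-hydroxy-2-methylprop-2-en-1-yl]-4,5-dimethyloxolan-2-one, via lithium enolate 9 (not isolated)
Conditions: LDA, THF, −78 °C; then 8, −78 °C; AcOH quench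
Reagents that add atoms: none
Why: Lithium enolate aldol addition through a Zimmerman–Traxler chair: the aldehyde should approach C1 anti to the adjacent C2 methyl and the C3 vinyl group, and the ring-locked E-enolate should favour the anti adduct, which sets C1 and the carbinol C6; the minor carbinol epimer is to be removed by chromatography.

**Step 7**
Reactants: 10 (3R,4S,5S)-5-ethenyl-3-[(1S)-1-hydroxy-2-methylprop-2-en-1-yl]-4,5-dimethyloxolan-2-one
Product: 11 (3R,4S,5S)-3-[(1S)-1-{[tert-butyl(dimethyl)silyl]oxy}-2-methylprop-2-en-1-yl]-5-ethenyl-4,5-dimethyloxolan-2-one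
Conditions: TBSOTf, 2,6-lutidine, CH2Cl2, −78 → 0 °C
Reagents that add atoms: tert-butyldimethylsilyl trifluoromethanesulfonate, CC(C)(C)[Si](C)(C)OS(=O)(=O)C(F)(F)F
Why: Silylation of the secondary alcohol keeps O6 distinct from O4 for the later selective acetylation and blocks retro-aldol and dehydration pathways.

**Step 8**
Reactants: 11 (3R,4S,5S)-3-[(1S)-1-{[tert-butyl(dimethyl)silyl]oxy}-2-methylprop-2-en-1-yl]-5-ethenyl-4,5-dimethyloxolan-2-one
Product: 12 (3R,4S,5S)-3-[(1S)-1-{[tert-butyl(dimethyl)silyl]oxy}-2-methylprop-2-en-1-yl]-5-ethenyl-4,5-dimethyloxolan-2-ol (anomer mixture)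
Conditions: DIBAL-H, CH2Cl2, −78 °C; Rochelle salt work-up
Reagents that add atoms: none
Why: Half-reduction of the γ-lactone to the lactol; the aluminium hemiacetal is stable at −78 °C and is not reduced further.

**Step 9**
Reactants: 12 (3R,4S,5S)-3-[(1S)-1-{[tert-butyl(dimethyl)silyl]oxy}-2-methylprop-2-en-1-yl]-5-ethenyl-4,5-dimethyloxolan-2-ol
Product: 13 (2E,4R,5S,6S)-4-[(1S)-1-{[tert-butyl(dimethyl)silyl]oxy}-2-methylprop-2-en-1-yl]-6-hydroxy-2,5,6-trimethylocta-2,7-dienal
Conditions: Ph3P=C(CH3)CHO, toluene, 95 °C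
Reagents that add atoms: 2-(triphenylphosphoranylidene)propanal, CC(C=O)=P(c1ccccc1)(c1ccccc1)c1ccccc1
Why: Wittig olefination of the lactol through its open hydroxy aldehyde form; the formyl-stabilised ylide should give the (E)-2-methyl enal and release the tertiary C3 hydroxyl.

**Step 10**
Reactants: 13 (2E,4R,5S,6S)-4-[(1S)-1-{[tert-butyl(dimethyl)silyl]oxy}-2-methylprop-2-en-1-yl]-6-hydroxy-2,5,6-trimethylocta-2,7-dienal
Product: 14 (2E)-3-[(1R,2S,5R,6S)-2-{[tert-butyl(dimethyl)silyl]oxy}-5-hydroxy-3,5,6-trimethylcyclohex-3-en-1-yl]-2-methylprop-2-enal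
Conditions: Grubbs II catalyst (5 mol %), CH2Cl2, 40 °C
Reagents that add atoms: none
Why: Ring-closing metathesis between the vinyl group on C3 and the isopropenyl group closes the cyclohexene with the C4=C5 double bond; the conjugated trisubstituted enal alkene should not take part.

**Step 11**
Reactants: 14 (2E)-3-[(1R,2S,5R,6S)-2-{[tert-butyl(dimethyl)silyl]oxy}-5-hydroxy-3,5,6-trimethylcyclohex-3-en-1-yl]-2-methylprop-2-enal
Product: 16 (2E)-3-[(1R,2S,3R,4R,5R,6S)-2-{[tert-butyl(dimethyl)silyl]oxy}-3,4,5-trihydroxy-3,5,6-trimethylcyclohexyl]-2-methylprop-2-enal, via osmate(VI) TMEDA ester 15 (not isolated)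
Conditions: OsO4 (1.05 equiv), TMEDA, CH2Cl2, −78 °C; then aq. Na2SO3, THF, 60 °C
Reagents that add atoms: osmium tetroxide, O=[Os](=O)(=O)=O; N,N,N′,N′-tetramethylethylenediamine, CN(C)CCN(C)C (kept only in 15)
Why: Hydrogen-bond-directed dihydroxylation: the OsO4·TMEDA complex is held by the free tertiary allylic C3 hydroxyl and should add to the ring alkene syn to it, on the face opposite the carbon substituents at C1, C2 and C3, which sets C4 and C5 with all four oxygens cis; the electron-poor enal alkene should react much more slowly.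

**Step 12**
Reactants: 16 (2E)-3-[(1R,2S,3R,4R,5R,6S)-2-{[tert-butyl(dimethyl)silyl]oxy}-3,4,5-trihydroxy-3,5,6-trimethylcyclohexyl]-2-methylprop-2-enal
Product: 17 (2E)-3-[(1R,2S,3R,4R,5R,6S)-4-acetoxy-2-{[tert-butyl(dimethyl)silyl]oxy}-3,5-dihydroxy-3,5,6-trimethylcyclohexyl]-2-methylprop-2-enal
Conditions: Ac2O, pyridine, DMAP (cat.), CH2Cl2, rt
Reagents that add atoms: acetic anhydride, CC(=O)OC(C)=O
Why: DMAP-catalysed acetylation should take the only free secondary hydroxyl (C4); the two tertiary hydroxyls do not react under these conditions.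

**Step 13**
Reactants: 17 (2E)-3-[(1R,2S,3R,4R,5R,6S)-4-acetoxy-2-{[tert-butyl(dimethyl)silyl]oxy}-3,5-dihydroxy-3,5,6-trimethylcyclohexyl]-2-methylprop-2-enal
Product: 18 (2E)-3-[(1R,2S,3S,4R,5R,6S)-4-acetoxy-2,3,5-trihydroxy-3,5,6-trimethylcyclohexyl]-2-methylprop-2-enal
Conditions: HF·pyridine, THF/pyridine, 0 °C → rt
Reagents that add atoms: none
Why: Fluoride-mediated desilylation under buffered, mildly acidic conditions that should leave the acetate and the enal untouched.

**Step 14**
Reactants: 18 (2E)-3-[(1R,2S,3S,4R,5R,6S)-4-acetoxy-2,3,5-trihydroxy-3,5,6-trimethylcyclohexyl]-2-methylprop-2-enal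
Product: 19 2-{(1E,3E)-4-[(1R,2S,3S,4R,5R,6S)-4-acetoxy-2,3,5-trihydroxy-3,5,6-trimethylcyclohexyl]-3-methylbuta-1,3-dien-1-yl}-4,4,5,5-tetramethyl-1,3,2-dioxaborolane
Conditions: CrCl2 (8 equiv), Cl2CHBpin, LiI, THF, rt
Reagents that add atoms: 2-(dichloromethyl)-4,4,5,5-tetramethyl-1,3,2-dioxaborolane, ClC(Cl)B1OC(C)(C)C(C)(C)O1
Why: Takai-type chromium(II) boron olefination of the aldehyde; the gem-dichromium reagent should give the (E)-alkenyl boronate, so the enal becomes the (1E,3E)-dienyl boronate.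

**Step 15**
Reactants: 20 prop-2-yn-1-ol
Product: 22 (2E)-3-iodo-2-methylprop-2-en-1-ol, via alkenylalane 21 (not isolated)
Conditions: Me3Al (3 equiv), Cp2ZrCl2 (cat.), CH2Cl2, 0 °C → rt; then I2, THF, −30 → 0 °C
Reagents that add atoms: trimethylaluminium, C[Al](C)C; iodine, II
Why: Negishi zirconium-catalysed carboalumination adds CH3 and Al syn across the alkyne with Al at the terminus, and iodinolysis with retention gives the (E)-iodoalkene.

**Step 16**
Reactants: 22 (2E)-3-iodo-2-methylprop-2-en-1-ol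
Product: 23 (2E)-3-iodo-2-methylprop-2-enal
Conditions: MnO2, CH2Cl2, rt
Reagents that add atoms: none
Why: Manganese dioxide oxidation of an allylic alcohol; neutral conditions preserve the alkene geometry and the C–I bond.

**Step 17**
Reactants: 24 methyl 2-methyl-3-oxopentanoate; 23 (2E)-3-iodo-2-methylprop-2-enal
Product: 26 methyl (6E)-5-hydroxy-7-iodo-2,4,6-trimethyl-3-oxohept-6-enoate (diastereomer mixture), via sodium lithium dienolate 25 (not isolated)
Conditions: NaH, THF, 0 °C; n-BuLi, 0 °C; then 23, −78 °C; AcOH quench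
Reagents that add atoms: none
Why: β-Keto ester dianion aldol: the more reactive γ-carbanion adds 1,2 to the enal; the diastereomer mixture is of no consequence because all three centres become sp2.

**Step 18**
Reactants: 26 methyl (6E)-5-hydroxy-7-iodo-2,4,6-trimethyl-3-oxohept-6-enoate
Product: 27 methyl (6E)-7-iodo-2,4,6-trimethyl-3,5-dioxohept-6-enoate
Conditions: Dess–Martin periodinane, CH2Cl2, rt
Reagents that add atoms: none
Why: Dess–Martin oxidation of the allylic secondary alcohol to the β,δ-diketo ester under non-basic conditions.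

**Step 19**
Reactants: 27 methyl (6E)-7-iodo-2,4,6-trimethyl-3,5-dioxohept-6-enoate
Product: 28 4-hydroxy-6-[(1E)-1-iodoprop-1-en-2-yl]-3,5-dimethyl-2H-pyran-2-one
Conditions: DBU, toluene, rt
Reagents that add atoms: none
Why: Base-mediated cyclisation of a β,δ-diketo ester: the enolate oxygen of the C5 ketone acylates on the ester (6-exo-trig) and loses methanol to give the 4-hydroxy-2-pyranone.

**Step 20**
Reactants: 28 4-hydroxy-6-[(1E)-1-iodoprop-1-en-2-yl]-3,5-dimethyl-2H-pyran-2-one
Product: 29 2-[(1E)-1-iodoprop-1-en-2-yl]-6-methoxy-3,5-dimethyl-4H-pyran-4-one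
Conditions: MeOSO2F, CH2Cl2, rt; then aq. NaHCO3
Reagents that add atoms: methyl fluorosulfonate, COS(=O)(=O)F
Why: Hard O-methylation of the neutral 4-hydroxy-2-pyranone at the lactone carbonyl oxygen, followed by loss of the hydroxyl proton, should give the 2-methoxy-4-pyranone regioisomer, the usual outcome with methyl fluorosulfonate.

**Step 21**
Reactants: 19 2-{(1E,3E)-4-[(1R,2S,3S,4R,5R,6S)-4-acetoxy-2,3,5-trihydroxy-3,5,6-trimethylcyclohexyl]-3-methylbuta-1,3-dien-1-yl}-4,4,5,5-tetramethyl-1,3,2-dioxaborolane; 29 2-[(1E)-1-iodoprop-1-en-2-yl]-6-methoxy-3,5-dimethyl-4H-pyran-4-one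
Product: 30 amaurone A
Conditions: Pd(dppf)Cl2·CH2Cl2 (10 mol %), aq. K3PO4, THF, rt, degassed, dark
Reagents that add atoms: none
Why: Suzuki–Miyaura alkenyl–alkenyl coupling: Pd(0) inserts into the C–I bond of 29 with retention, the phosphate-activated boronate 19 transfers its dienyl group with retention, and reductive elimination forms the =CH–CH= bond of the triene. The closest known reaction type is the stereospecific coupling of (E)-alkenyl iodides with (E)-alkenyl pinacol boronates used to assemble polyenes. No ring is closed and no stereocentre is created; the three E double bonds are carried over unchanged from 29 and 19. The step needs chemoselectivity for C–I and C–B over the free hydroxyls, the C4 acetate and the pyranone, which the mild aqueous phosphate base at room temperature, the hindered position of the acetate and the fast oxidative addition of the electron-poor pyranone-conjugated iodide should secure. Exclusion of light and oxygen should keep the triene from E/Z isomerisation.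

**Compound list**
1 | (2E)-2-methylbut-2-en-1-ol | OC/C(C)=C/C | starting material
2 | [(2S,3S)-2,3-dimethyloxiran-2-yl]methanol | OC[C@]1(C)O[C@H]1C | intermediate
3 | (2R,3S)-2,3-dimethylhex-5-ene-1,2-diol | OC[C@](C)(O)[C@@H](C)CC=C | intermediate
4 | (3S,4R)-4,5-dihydroxy-3,4-dimethylpentanoic acid (not isolated) | OC[C@](C)(O)[C@@H](C)CC(=O)O | intermediate
5 | (4S,5R)-5-(hydroxymethyl)-4,5-dimethyloxolan-2-one | O=C1C[C@H](C)[C@@](C)(O1)CO | intermediate
6 | (2R,3S)-2,3-dimethyl-5-oxooxolane-2-carbaldehyde | O=C1C[C@H](C)[C@@](C)(O1)C=O | intermediate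
7 | (4S,5S)-5-ethenyl-4,5-dimethyloxolan-2-one | O=C1C[C@H](C)[C@@](C)(O1)C=C | intermediate
8 | 2-methylprop-2-enal (methacrolein) | C=C(C)C=O | starting material
9 | lithium (4S,5S)-5-ethenyl-4,5-dimethyl-4,5-dihydrofuran-2-olate (not isolated) | [Li]OC1=C[C@H](C)[C@@](C)(O1)C=C | intermediate
10 | (3R,4S,5S)-5-ethenyl-3-[(1S)-1-hydroxy-2-methylprop-2-en-1-yl]-4,5-dimethyloxolan-2-one | O=C1[C@@H]([C@H](O)C(C)=C)[C@H](C)[C@@](C)(O1)C=C | intermediate
11 | (3R,4S,5S)-3-[(1S)-1-{[tert-butyl(dimethyl)silyl]oxy}-2-methylprop-2-en-1-yl]-5-ethenyl-4,5-dimethyloxolan-2-one | O=C1[C@@H]([C@H](O[Si](C)(C)C(C)(C)C)C(C)=C)[C@H](C)[C@@](C)(O1)C=C | intermediate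
12 | (3R,4S,5S)-3-[(1S)-1-{[tert-butyl(dimethyl)silyl]oxy}-2-methylprop-2-en-1-yl]-5-ethenyl-4,5-dimethyloxolan-2-ol (anomer mixture) | OC1[C@@H]([C@H](O[Si](C)(C)C(C)(C)C)C(C)=C)[C@H](C)[C@@](C)(O1)C=C | intermediate
13 | (2E,4R,5S,6S)-4-[(1S)-1-{[tert-butyl(dimethyl)silyl]oxy}-2-methylprop-2-en-1-yl]-6-hydroxy-2,5,6-trimethylocta-2,7-dienal | O=C/C(C)=C/[C@@H]([C@H](O[Si](C)(C)C(C)(C)C)C(C)=C)[C@H](C)[C@@](C)(O)C=C | intermediate
14 | (2E)-3-[(1R,2S,5R,6S)-2-{[tert-butyl(dimethyl)silyl]oxy}-5-hydroxy-3,5,6-trimethylcyclohex-3-en-1-yl]-2-methylprop-2-enal | O=C/C(C)=C/[C@@H]1[C@H](C)[C@@](C)(O)C=C(C)[C@H]1O[Si](C)(C)C(C)(C)C | intermediate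
15 | cyclic C4,C5-osmate(VI) ester of 14 with TMEDA on osmium (not isolated) | O=C/C(C)=C/[C@@H]1[C@H](C)[C@@](C)(O)[C@H]2O[Os-2]3(=O)(=O)(O[C@@]2(C)[C@H]1O[Si](C)(C)C(C)(C)C)[N+](C)(C)CC[N+]3(C)C | intermediate
16 | (2E)-3-[(1R,2S,3R,4R,5R,6S)-2-{[tert-butyl(dimethyl)silyl]oxy}-3,4,5-trihydroxy-3,5,6-trimethylcyclohexyl]-2-methylprop-2-enal | O=C/C(C)=C/[C@@H]1[C@H](C)[C@@](C)(O)[C@@H](O)[C@@](C)(O)[C@H]1O[Si](C)(C)C(C)(C)C | intermediate
17 | (2E)-3-[(1R,2S,3R,4R,5R,6S)-4-acetoxy-2-{[tert-butyl(dimethyl)silyl]oxy}-3,5-dihydroxy-3,5,6-trimethylcyclohexyl]-2-methylprop-2-enal | O=C/C(C)=C/[C@@H]1[C@H](C)[C@@](C)(O)[C@@H](OC(C)=O)[C@@](C)(O)[C@H]1O[Si](C)(C)C(C)(C)C | intermediate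
18 | (2E)-3-[(1R,2S,3S,4R,5R,6S)-4-acetoxy-2,3,5-trihydroxy-3,5,6-trimethylcyclohexyl]-2-methylprop-2-enal | O=C/C(C)=C/[C@@H]1[C@H](C)[C@@](C)(O)[C@@H](OC(C)=O)[C@@](C)(O)[C@H]1O | intermediate
19 | 2-{(1E,3E)-4-[(1R,2S,3S,4R,5R,6S)-4-acetoxy-2,3,5-trihydroxy-3,5,6-trimethylcyclohexyl]-3-methylbuta-1,3-dien-1-yl}-4,4,5,5-tetramethyl-1,3,2-dioxaborolane | CC1(C)OB(/C=C/C(C)=C/[C@@H]2[C@H](C)[C@@](C)(O)[C@@H](OC(C)=O)[C@@](C)(O)[C@H]2O)OC1(C)C | intermediate
20 | prop-2-yn-1-ol | C#CCO | starting material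
21 | dimethylaluminium (2E)-3-(dimethylalumanyl)-2-methylprop-2-en-1-olate (not isolated) | C[Al](C)OC/C(C)=C/[Al](C)C | intermediate
22 | (2E)-3-iodo-2-methylprop-2-en-1-ol | OC/C(C)=C/I | intermediate
23 | (2E)-3-iodo-2-methylprop-2-enal | O=C/C(C)=C/I | intermediate
24 | methyl 2-methyl-3-oxopentanoate | CCC(=O)C(C)C(=O)OC | starting material
25 | sodium lithium dienolate of 24 (not isolated) | CC=C(O[Li])C(C)=C(O[Na])OC | intermediate
26 | methyl (6E)-5-hydroxy-7-iodo-2,4,6-trimethyl-3-oxohept-6-enoate (diastereomer mixture) | COC(=O)C(C)C(=O)C(C)C(O)/C(C)=C/I | intermediate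
27 | methyl (6E)-7-iodo-2,4,6-trimethyl-3,5-dioxohept-6-enoate | COC(=O)C(C)C(=O)C(C)C(=O)/C(C)=C/I | intermediate
28 | 4-hydroxy-6-[(1E)-1-iodoprop-1-en-2-yl]-3,5-dimethyl-2H-pyran-2-one | O=c1oc(/C(C)=C/I)c(C)c(O)c1C | intermediate
29 | 2-[(1E)-1-iodoprop-1-en-2-yl]-6-methoxy-3,5-dimethyl-4H-pyran-4-one | COc1oc(/C(C)=C/I)c(C)c(=O)c1C | intermediate
30 | amaurone A | COc1oc(/C(C)=C/C=C/C(C)=C/[C@@H]2[C@H](C)[C@@](C)(O)[C@@H](OC(C)=O)[C@@](C)(O)[C@H]2O)c(C)c(=O)c1C | target

**Step count.** Total: 21 steps. Longest linear sequence: 15 steps (steps 1–14 and 21); the pyranone branch is 6 steps (15–20).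

**Steps most likely to fail, with fallbacks**

Step 9. The hindered lactol 12 may open too slowly toward the weakly nucleophilic formyl ylide, so that on prolonged heating β-elimination of silanol or oxa-Michael closure of the tertiary hydroxyl onto the new enal competes. The fallback sets out from 12 and returns to 13. The more nucleophilic ester ylide ethyl 2-(triphenylphosphoranylidene)propanoate (toluene, 80 °C) should give the ethyl (E)-dienoate F1. Its ester is reduced with DIBAL-H (CH2Cl2, −78 °C) to the allylic alcohol F2, which is re-oxidised with MnO2 to 13. The enal is thus reached at lower temperature by a redox detour instead of a direct olefination.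

Step 19. In 27 the diketonate oxygen, or DBU itself, may add to the iodine-bearing carbon of the β-iodo enone and expel iodide (6-endo addition–elimination to a 2-unsubstituted γ-pyranone) in competition with acylation at the ester. The fallback sets out from 26 and returns to 28. The ring is closed before the enone exists: base-mediated lactonisation of the δ-hydroxy β-keto ester 26 (K2CO3, MeOH, rt) should give the dihydropyranone F3. This is then dehydrogenated across C5–C6 with DDQ (1,4-dioxane, 80 °C) to the 4-hydroxy-2-pyranone 28.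

Step 14. Chromium(III) alkoxides formed from the three free hydroxyls may slow the gem-dichromium addition and erode conversion or E-selectivity, and the dienyl boronate may protodeboronate on isolation. The fallback sets out from 18 and 29 and returns at 30. The iodoform variant of the Takai olefination (CHI3, CrCl2, THF/1,4-dioxane) should convert 18 into the (1E,3E)-dienyl iodide F4. Compound 29 is stannylated (Me3SnSnMe3, Pd(PPh3)4, toluene, 80 °C) to the alkenylstannane F5. The two are joined by a Stille coupling under neutral conditions (Pd(PPh3)4, copper(I) thiophene-2-carboxylate, Bu4N Ph2PO2, DMF, rt) to give 30 directly. The polarity of the final coupling is inverted and no boron reagent is needed.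

**Further compounds**
F1 | step 9 | ethyl (2E,4R,5S,6S)-4-[(1S)-1-{[tert-butyl(dimethyl)silyl]oxy}-2-methylprop-2-en-1-yl]-6-hydroxy-2,5,6-trimethylocta-2,7-dienoate | CCOC(=O)/C(C)=C/[C@@H]([C@H](O[Si](C)(C)C(C)(C)C)C(C)=C)[C@H](C)[C@@](C)(O)C=C
F2 | step 9 | (2E,4R,5S,6S)-4-[(1S)-1-{[tert-butyl(dimethyl)silyl]oxy}-2-methylprop-2-en-1-yl]-2,5,6-trimethylocta-2,7-diene-1,6-diol | OC/C(C)=C/[C@@H]([C@H](O[Si](C)(C)C(C)(C)C)C(C)=C)[C@H](C)[C@@](C)(O)C=C
F3 | step 19 | 4-hydroxy-6-[(1E)-1-iodoprop-1-en-2-yl]-3,5-dimethyl-5,6-dihydro-2H-pyran-2-one | O=C1OC(/C(C)=C/I)C(C)C(O)=C1C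
F4 | step 14 | (1R,2S,3S,4R,5S,6R)-2,4,6-trihydroxy-3-[(1E,3E)-4-iodo-2-methylbuta-1,3-dien-1-yl]-2,4,5-trimethylcyclohexyl acetate (iodide analogue of 19) | I/C=C/C(C)=C/[C@@H]1[C@H](C)[C@@](C)(O)[C@@H](OC(C)=O)[C@@](C)(O)[C@H]1O
F5 | step 14 | 2-methoxy-3,5-dimethyl-6-[(1E)-1-(trimethylstannyl)prop-1-en-2-yl]-4H-pyran-4-one | COc1oc(/C(C)=C/[Sn](C)(C)C)c(C)c(=O)c1C
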